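Compound numbers are fixed as follows and are used in every section: 1–5 and 7–10 belong to the ring A/side-chain fragment (6 is the aryllithium made in the flask), 11–12 to the ring B precursor, 13 is the product of the key step, 14–20 lead to the aldehyde, 21–22 are the sulfone and its anion, 23 is the bis-silyl ether and 24 the target.

## Structural features

The target 24 is an 8-O-4' neolignan. Ring A, a 4-hydroxy-3,5-dimethoxyphenyl group, sits on C7 of the chain C7–C8–C9; C7 carries a free secondary hydroxyl, C9 is a methyl group, and the oxygen on C8 is bound to C4' of ring B. Ring B carries methoxy groups at C3' and C5' and an (E)-prop-1-enyl group (C7'–C9') at C1'. C7 (R) and C8 (S) are neighbouring stereocentres in the anti (erythro) relationship; the only other stereo-element is the E double bond C7'=C8'. The fragile parts are the benzylic C7 carbinol para to a free phenol (under acid it ionises towards a quinone methide and C7 would scramble), the electron-rich propenylarene (no acid, no electrophile, no hydrogenation) and the easily oxidised phenol. The real difficulty is the C8–O4' bond: a secondary alkyl aryl ether whose aryl carbon lies between two methoxy groups on an electron-rich ring. Attack of an alkoxide at C4' is therefore hindered and electronically disfavoured, and attack of the phenoxide at C8 puts the configuration at risk. The key step uses the fact that C3', C4' and C5' carry three neighbouring oxygens: they correspond to C1, C2 and C3 of a cyclohexane-1,3-dione whose C5 is C1', so C4' can be reached as the carbenoid carbon of a 2-diazo-1,3-dione. Ring B is symmetric about the C1'–C4' axis, so enolisation, methylation and dehydrogenation raise no regiochemical question.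

## Logic of the disconnections

24 back to 23. No skeletal bond is cut; the O–H bonds at O7 and at the ring A phenol are exchanged for O–Si bonds. The phenol/benzylic carbinol pair is the acid- and oxidation-sensitive part of 24, and as two silyl ethers it is inert to base, hydride, enolate and carbenoid chemistry. The gain is that every earlier intermediate is robust; the demand is a final deprotection that is neither acidic nor harmful to the propenyl group.

23 back to 20 and 21. The C7'=C8' double bond is cut. The propenyl group would survive neither the hydrogenolysis of step 7 nor the carbenoid of step 9 nor the dehydrogenation of step 11, so it must come after all of them. Ring B then carries only an aldehyde and 21 is bought. The forward step must be E-selective and must not epimerise C8.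

20 back to 18 through 19. Only the oxidation level of C7' changes. An ester is a spectator that survives diazo transfer, the carbenoid step and enolate chemistry. The demand is a clean stop at the aldehyde, met by reduction to the alcohol and selective benzylic oxidation.

18 back to 13 through 17 and 14. The two O–CH3 bonds at O3' and O5' are cut and the aromatic unsaturation of ring B is taken back by two hydrogens. C4' thereby becomes C2 of a 1,3-dicarbonyl compound. The forward aromatisation must avoid acid and strong oxidants because of ring A and the benzylic silyl ether; it is therefore run on the methyl enol ether 14 through its enolate.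

13 back to 10 and 12. The O8–C4' bond is cut. This divides the molecule into a fragment with both stereocentres and an achiral ring B precursor, and it moves the bond formation from a crowded arene carbon to an open carbenoid carbon. The forward step must insert into the one free hydroxyl faster than the carbenoid rearranges, dimerises or attacks ring A.

12 back to 11. The C=N2 bond is cut; 11 is bought. The forward step is a diazo transfer to an active methylene group.

10 back to 8 through 9. The O7–Si bond is cut and the benzyl group on O8 is restored. The two secondary oxygens are told apart by their history: O8 is benzylated from the start, O7 is silylated when it appears, and O8 is then freed. The demand is a neutral debenzylation without silyl migration or loss of the benzylic C7–O bond.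

8 back to 7. The C7–H bond is cut. C7 is then set from C8 by hydride delivery within a chelate. The demand is high anti selectivity.

7 back to 3 and 5 (through 6). The C1–C7 bond is cut between an aryl nucleophile and an acyl electrophile. The demand is a single addition without enolisation at C8.

3 back to 1 through 2, and 5 back to 4. Only O–benzyl, amide C–N and O–Si bonds are cut; 1 and 4 are bought. C8 comes from the chiral pool and must not racemise in the benzylation or the amide formation.

## Other disconnections considered

Alternative 1: The cut is C8–C9. The aryloxymethyl ketone A2 would be made from the phenol A1 and the α-bromo ketone of O-allyl ring A by displacement at a primary carbon. The forward key step would methylate its enolate (solid CsOH, MeI, an N-benzylcinchonidinium salt as chiral counter-ion) to give A3. A chelation-controlled reduction to the anti alcohol A4 and deallylation with Pd(PPh3)4 (zerovalent palladium) would follow.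
- In favour: the hindered ether is formed by a phenoxide attacking an unhindered primary carbon. On this point the alternative is at least the equal of the carbenoid solution and is simpler to run. The stereocentre is made catalytically, and about six steps would suffice, which is clearly better than the chosen plan.
- Against: A3 keeps an acidic C8–H next to an aryl ketone. Under the solid hydroxide it can enolise again, which would erode the enantiomeric purity and allow a second methylation. Ion-pair control over an acyclic α-aryloxy enolate of undefined geometry is much less secure than in the usual cases where the product is no longer enolisable. C7 would then depend on chelation by a weakly basic aryl ether oxygen.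
- Comparison: the same bonds result. In the alternative both stereocentres rest on a catalyst and on a subsequent reduction with no chiral-pool anchor. The chosen plan buys C8, never exposes it to base after 7, and sets C7 in a well-defined chelate. It is safer in stereochemistry and about ten steps longer.

Alternative 2: The cut is C7–C8. The titanium enolate (TiCl4, amine base) of the N-(aryloxyacetyl)oxazolidinethione A5 would add to the silylated aldehyde A6, itself activated by more TiCl4, to give the anti adduct A7 with C9 as the imide carbonyl. Reductive removal of the auxiliary, deoxygenation of the resulting C9 alcohol to the methyl group and desilylation would follow.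
- In favour: one C–C bond formation sets both stereocentres in the anti relationship. The ether bond is again made at a primary carbon, from A1 and a haloacetate. The plan is convergent, the auxiliary is recoverable, and eight or nine steps should be enough, fewer than in the chosen plan. On convergence it is the equal of the chosen plan, and on the number of stereocentres set per step it is better.
- Against: C9 arrives at the wrong oxidation level. Taking the imide down to a methyl group costs three or so steps, and the activated C9 sulfonate would sit 1,3 to the C7 hydroxyl, inviting oxetane formation. Excess TiCl4 would meet the acid-sensitive propenylarene and an aryl silyl ether. The bulky 2,6-dimethoxyaryloxy group can bind titanium through its methoxy groups, so the enolate geometry and the anti selectivity are uncertain. A6 is a weak electrophile.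
- Comparison: the alternative controls the absolute configuration by an auxiliary and the chosen plan by lactate; both are sound in principle. The alternative reaches the right skeleton but not the right functional level at C9, whereas in the chosen plan C9 is the lactate methyl group from the outset.

Alternative 3: The cut is C1–C7. The aldehyde A8 would come from A1 and a lactate ester of the R series by Mitsunobu inversion and half-reduction. The bromide 5 would be lithiated to 6, transmetalated with ClTi(OiPr)3 and added to A8 under Felkin–Anh control to give A9, which is one desilylation away from 24.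
- In favour: this is the shortest plan, about five steps in the longest line. It shares 5 and 6 with the chosen route, uses only classical reactions, and its key step delivers the complete skeleton. In step economy and convergence it is better than the chosen plan.
- Against: A8 is an α-aryloxy aldehyde that enolises and hydrates easily, so C8 is at risk. C7 is set by acyclic stereocontrol, which for aryltitanium additions to α-oxygenated aldehydes is usually only moderate and can be eroded by chelation through the methoxy groups. Erythro and threo isomers of this class are hard to separate. The ether bond is made with inversion and needs the less common lactate antipode.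
- Comparison: both plans pass C8 through an α-oxygenated carbonyl compound (7 in the chosen plan, A8 here), so that difference is one of degree. The chosen plan sets C7 in a cyclic zinc chelate, which is the more reliable element. It pays for this with about nine more steps in the longest line. A variant of this alternative serves as the fallback for the key step.

Key step: step 9

Remarks on the chemistry and shorthand:
- The target SMILES was re-read as (7R,8S), the anti pair with an E propenyl group. The structures of both key-step partners and of the key-step product agree with it, so no structural correction was needed.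
- The silyl pattern of the alcohol partner is kept: TBS on O7, TIPS on the phenol. The design changes lie around it:
  - The key step uses a solvent without π bonds and slow addition of the diazo compound.
  - The aromatisation is run on the methyl enol ether under cold, basic, non-oxidising conditions.
  - The ester is taken to the aldehyde in two steps.
- Assumption: the ring carbon that bears the ester in 13–15 is carried as a mixture of both configurations; this has no consequence because it becomes C1' of the arene.
- Shorthand: Ar = 3,5-dimethoxy-4-(triisopropylsilyloxy)phenyl. QO– = [(1R,2S)-1-(tert-butyldimethylsilyloxy)-1-Ar-propan-2-yl]oxy, that is O8 on C8 (S, with the methyl group C9) next to C7 (R, carrying OTBS and Ar).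

## Route

Step 1
Reactants: 1 ethyl (S)-lactate
Product: 2 ethyl (S)-2-(benzyloxy)propanoate
Conditions: BnOC(=NH)CCl3, TfOH (cat.), cyclohexane/CH2Cl2, rt
Reagents that add atoms: benzyl 2,2,2-trichloroacetimidate, ClC(Cl)(Cl)C(=N)OCc1ccccc1
Why: Acid-catalysed O-benzylation with a trichloroacetimidate; no base is present, so the α-centre cannot enolise and the S configuration of lactate should be kept.

Step 2
Reactants: 2 ethyl (S)-2-(benzyloxy)propanoate
Product: 3 (S)-2-(benzyloxy)-N-methoxy-N-methylpropanamide
Conditions: MeNH(OMe)·HCl, iPrMgCl, THF, −20 → 0 °C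
Reagents that add atoms: N,O-dimethylhydroxylamine hydrochloride, CNOC.Cl
Why: Aminolysis of the ester by the chloromagnesium amide formed in the flask (Weinreb amide synthesis); the low temperature and the weakly basic amide should leave C8 untouched.

Step 3
Reactants: 4 4-bromo-2,6-dimethoxyphenol
Product: 5 (4-bromo-2,6-dimethoxyphenoxy)triisopropylsilane
Conditions: TIPSCl, imidazole, DMF, rt
Reagents that add atoms: chlorotriisopropylsilane, CC(C)[Si](Cl)(C(C)C)C(C)C
Why: Silylation of a phenol; the TIPS ether between two methoxy groups should withstand the organolithium, hydride, enolate and carbonate conditions that follow and falls to fluoride at the end.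

Step 4
Reactants: 5 (4-bromo-2,6-dimethoxyphenoxy)triisopropylsilane; 3 (S)-2-(benzyloxy)-N-methoxy-N-methylpropanamide
Product: 7 (S)-2-(benzyloxy)-1-[3,5-dimethoxy-4-(triisopropylsilyloxy)phenyl]propan-1-one, via aryllithium 6 (not isolated)
Conditions: n-BuLi, THF, −78 °C; then 3, −78 → −20 °C; aq. NH4Cl
Reagents that add atoms: none
Why: Bromine–lithium exchange followed by Weinreb ketone synthesis forms C1–C7; the chelated tetrahedral intermediate prevents a second addition and keeps the C8–H from being removed until the cold quench.

Step 5
Reactants: 7 (S)-2-(benzyloxy)-1-[3,5-dimethoxy-4-(triisopropylsilyloxy)phenyl]propan-1-one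
Product: 8 (1R,2S)-2-(benzyloxy)-1-[3,5-dimethoxy-4-(triisopropylsilyloxy)phenyl]propan-1-ol
Conditions: Zn(BH4)2, Et2O, −30 → 0 °C
Reagents that add atoms: none
Why: Chelation-controlled (Cram chelate) reduction: zinc bridges the carbonyl oxygen and the benzyloxy oxygen, and hydride enters from the face of the small hydrogen on C8, which should set C7 as R, anti to C8.

Step 6
Reactants: 8 (1R,2S)-2-(benzyloxy)-1-[3,5-dimethoxy-4-(triisopropylsilyloxy)phenyl]propan-1-ol
Product: 9 (1R,2S)-2-(benzyloxy)-1-(tert-butyldimethylsilyloxy)-1-[3,5-dimethoxy-4-(triisopropylsilyloxy)phenyl]propane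
Conditions: TBSOTf, 2,6-lutidine, CH2Cl2, −78 → 0 °C
Reagents that add atoms: tert-butyldimethylsilyl trifluoromethanesulfonate, CC(C)(C)[Si](C)(C)OS(=O)(=O)C(F)(F)F
Why: Silylation of a hindered secondary alcohol with a silyl triflate and a hindered base; the buffered cold conditions should not ionise the electron-rich benzylic position.

Step 7
Reactants: 9 (1R,2S)-2-(benzyloxy)-1-(tert-butyldimethylsilyloxy)-1-[3,5-dimethoxy-4-(triisopropylsilyloxy)phenyl]propane
Product: 10 (1R,2S)-1-(tert-butyldimethylsilyloxy)-1-[3,5-dimethoxy-4-(triisopropylsilyloxy)phenyl]propan-2-ol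
Conditions: H2 (1 atm), 10% Pd/C, EtOAc, rt
Reagents that add atoms: none
Why: Hydrogenolysis of the benzyl ether; in a neutral aprotic solvent the silyl ethers should neither cleave nor migrate, and the hindered benzylic C7–O silyl ether should be cut far more slowly than the O-benzyl group.

Step 8
Reactants: 11 ethyl 3,5-dioxocyclohexane-1-carboxylate
Product: 12 ethyl 4-diazo-3,5-dioxocyclohexane-1-carboxylate
Conditions: 4-acetamidobenzenesulfonyl azide, Et3N, MeCN, 0 °C → rt
Reagents that add atoms: 4-acetamidobenzenesulfonyl azide, CC(=O)Nc1ccc(cc1)S(=O)(=O)N=[N+]=[N-]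
Why: Regitz diazo transfer to the doubly activated methylene group of a cyclic 1,3-dione, with a sulfonyl azide that is comparatively safe to handle.

Step 9
Reactants: 10 (1R,2S)-1-(tert-butyldimethylsilyloxy)-1-[3,5-dimethoxy-4-(triisopropylsilyloxy)phenyl]propan-2-ol; 12 ethyl 4-diazo-3,5-dioxocyclohexane-1-carboxylate
Product: 13 ethyl 3-hydroxy-5-oxo-4-(QO)cyclohex-3-ene-1-carboxylate
Conditions: Rh2(OAc)4 (2 mol %), 10 (1.2 equiv), slow addition of 12, ClCH2CH2Cl, 70 °C
Reagents that add atoms: none
Why: Rh2(OAc)4, a divalent rhodium dimer, takes N2 from 12 and gives an acceptor/acceptor rhodium carbenoid at the carbon between the two carbonyls, the future C4'. The lone pair of the one free hydroxyl (O8 of 10) adds to this carbon to give a rhodium-associated oxonium ylide, and a proton shift from oxygen to carbon releases the catalyst and the 2-alkoxy-1,3-dione, which settles as enol 13. The closest known reaction type is the rhodium-carbenoid O–H insertion of 2-diazocyclohexane-1,3-diones and other diazo dicarbonyl compounds into alcohols. No ring closes and the only new skeletal bond is O8–C4'. No lasting stereocentre is made: the C8–O bond is never broken, so C8 stays S, C7 is a spectator, and the ester-bearing ring carbon is stereogenic only while the enol is unsymmetrical and loses that property in step 11. The step needs O–H insertion to win over Wolff rearrangement, carbene dimerisation, attack on ring A and a second insertion into the acidic enol O–H of 13. This should be secured by the high electrophilicity of the carbenoid towards the only alcohol lone pair present, by slow addition of 12 to a slight excess of 10 (the excess is recovered), by a solvent without C=C or arene π bonds, and by the silyl groups and methoxy flanks that shield ring A and the other oxygens. The crowded, electron-rich arene carbon that defeats direct arylation is avoided because the reacting carbon is an open sp2 carbenoid carbon.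

Step 10
Reactants: 13 ethyl 3-hydroxy-5-oxo-4-(QO)cyclohex-3-ene-1-carboxylate
Product: 14 ethyl 3-methoxy-5-oxo-4-(QO)cyclohex-3-ene-1-carboxylate
Conditions: Me3SiCHN2, MeOH/toluene, 0 °C → rt
Reagents that add atoms: (trimethylsilyl)diazomethane, C[Si](C)(C)C=[N+]=[N-]
Why: O-methylation of an acidic enol (a vinylogous acid) by a diazoalkane under neutral conditions; the first C3'/C5' methoxy group is installed, the silyl ethers are not touched, and either enol oxygen gives the same constitution because the dione is symmetric.

Step 11
Reactants: 14 ethyl 3-methoxy-5-oxo-4-(QO)cyclohex-3-ene-1-carboxylate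
Product: 17 ethyl 3-hydroxy-5-methoxy-4-(QO)benzoate, via lithium dienolate 15 (not isolated), via cyclohexadienone 16 (not isolated)
Conditions: LiN(iPr)2, THF, −78 °C; then PhS(Cl)=NtBu, −78 °C → rt; aq. NH4Cl
Reagents that add atoms: none
Why: Enolate dehydrogenation with N-tert-butylbenzenesulfinimidoyl chloride: kinetic deprotonation of the vinylogous ester at the α' carbon, S-attack of the enolate on the reagent and intramolecular syn elimination give dienone 16, which tautomerises to the phenol. Any other enolate regiochemistry (ester α-carbon or γ-carbon) would lead to a dienone that is a tautomer of the same phenol, and the cold, non-acidic, non-oxidising medium spares ring A and the benzylic silyl ether.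

Step 12
Reactants: 17 ethyl 3-hydroxy-5-methoxy-4-(QO)benzoate
Product: 18 ethyl 3,5-dimethoxy-4-(QO)benzoate
Conditions: MeI, K2CO3, acetone, rt
Reagents that add atoms: iodomethane, CI
Why: Williamson methylation of the one free phenol; anhydrous carbonate in acetone should not cleave the hindered aryl TIPS ether, which is why TIPS and not a smaller silyl group protects ring A.

Step 13
Reactants: 18 ethyl 3,5-dimethoxy-4-(QO)benzoate
Product: 19 [3,5-dimethoxy-4-(QO)phenyl]methanol
Conditions: iBu2AlH (2.5 equiv), CH2Cl2, −78 → 0 °C; aq. potassium sodium tartrate (KNaC4H4O6)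
Reagents that add atoms: none
Why: Full hydride reduction of an aryl ester to the benzylic alcohol; this avoids the unreliable partial reduction of an electron-rich benzoate, and silyl ethers and aryl ethers are inert.

Step 14
Reactants: 19 [3,5-dimethoxy-4-(QO)phenyl]methanol
Product: 20 3,5-dimethoxy-4-(QO)benzaldehyde
Conditions: MnO2, CH2Cl2, rt
Reagents that add atoms: none
Why: Selective oxidation of a primary benzylic alcohol by activated MnO2; it stops at the aldehyde and no other oxidisable hydroxyl is free.

Step 15
Reactants: 20 3,5-dimethoxy-4-(QO)benzaldehyde; 21 5-(ethylsulfonyl)-1-phenyl-1H-tetrazole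
Product: 23 1,3-dimethoxy-5-[(E)-prop-1-en-1-yl]-2-(QO)benzene, via potassium sulfonyl carbanion 22 (not isolated)
Conditions: KN(SiMe3)2, 1,2-dimethoxyethane, −60 °C; then 20, −60 °C → rt
Reagents that add atoms: none
Why: Julia–Kocienski olefination: addition of the metalated sulfone to the aldehyde, Smiles rearrangement, and loss of SO2 and tetrazolate form C7'=C8'. With the phenyltetrazolyl sulfone, a potassium counter-ion and an aryl aldehyde the E alkene should predominate, and the aldehyde has no α-hydrogen and lies far from C8.

Step 16
Reactants: 23 1,3-dimethoxy-5-[(E)-prop-1-en-1-yl]-2-(QO)benzene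
Product: 24 (1R,2S)-2-{2,6-dimethoxy-4-[(E)-prop-1-en-1-yl]phenoxy}-1-(4-hydroxy-3,5-dimethoxyphenyl)propan-1-ol
Conditions: Bu4NF, AcOH, THF, 0 °C → rt
Reagents that add atoms: none
Why: Fluoride cleavage of the secondary TBS ether and the aryl TIPS ether in one operation; the acetic acid buffer keeps the medium from becoming strongly basic, and no acid strong enough to ionise C7 is present, so both stereocentres and the E alkene should be kept.

## Compound list

1 | ethyl (S)-lactate | C[C@H](O)C(=O)OCC | starting material
2 | ethyl (S)-2-(benzyloxy)propanoate | C[C@H](OCc1ccccc1)C(=O)OCC | intermediate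
3 | (S)-2-(benzyloxy)-N-methoxy-N-methylpropanamide | C[C@H](OCc1ccccc1)C(=O)N(C)OC | intermediate
4 | 4-bromo-2,6-dimethoxyphenol | COc1cc(Br)cc(OC)c1O | starting material
5 | (4-bromo-2,6-dimethoxyphenoxy)triisopropylsilane | COc1cc(Br)cc(OC)c1O[Si](C(C)C)(C(C)C)C(C)C | intermediate
6 | [3,5-dimethoxy-4-(triisopropylsilyloxy)phenyl]lithium | [Li]c1cc(OC)c(O[Si](C(C)C)(C(C)C)C(C)C)c(OC)c1 | intermediate (not isolated)
7 | (S)-2-(benzyloxy)-1-[3,5-dimethoxy-4-(triisopropylsilyloxy)phenyl]propan-1-one | C[C@H](OCc1ccccc1)C(=O)c1cc(OC)c(O[Si](C(C)C)(C(C)C)C(C)C)c(OC)c1 | intermediate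
8 | (1R,2S)-2-(benzyloxy)-1-[3,5-dimethoxy-4-(triisopropylsilyloxy)phenyl]propan-1-ol | C[C@H](OCc1ccccc1)[C@H](O)c1cc(OC)c(O[Si](C(C)C)(C(C)C)C(C)C)c(OC)c1 | intermediate
9 | (1R,2S)-2-(benzyloxy)-1-(tert-butyldimethylsilyloxy)-1-[3,5-dimethoxy-4-(triisopropylsilyloxy)phenyl]propane | C[C@H](OCc1ccccc1)[C@H](O[Si](C)(C)C(C)(C)C)c1cc(OC)c(O[Si](C(C)C)(C(C)C)C(C)C)c(OC)c1 | intermediate
10 | (1R,2S)-1-(tert-butyldimethylsilyloxy)-1-[3,5-dimethoxy-4-(triisopropylsilyloxy)phenyl]propan-2-ol | O[C@@H](C)[C@H](O[Si](C)(C)C(C)(C)C)c1cc(OC)c(O[Si](C(C)C)(C(C)C)C(C)C)c(OC)c1 | intermediate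
11 | ethyl 3,5-dioxocyclohexane-1-carboxylate | CCOC(=O)C1CC(=O)CC(=O)C1 | starting material
12 | ethyl 4-diazo-3,5-dioxocyclohexane-1-carboxylate | CCOC(=O)C1CC(=O)C(=[N+]=[N-])C(=O)C1 | intermediate
13 | ethyl 3-hydroxy-5-oxo-4-(QO)cyclohex-3-ene-1-carboxylate (enol of the 2-alkoxy-1,3-dione) | CCOC(=O)C1CC(O)=C(O[C@@H](C)[C@H](O[Si](C)(C)C(C)(C)C)c2cc(OC)c(O[Si](C(C)C)(C(C)C)C(C)C)c(OC)c2)C(=O)C1 | intermediate
14 | ethyl 3-methoxy-5-oxo-4-(QO)cyclohex-3-ene-1-carboxylate | CCOC(=O)C1CC(OC)=C(O[C@@H](C)[C@H](O[Si](C)(C)C(C)(C)C)c2cc(OC)c(O[Si](C(C)C)(C(C)C)C(C)C)c(OC)c2)C(=O)C1 | intermediate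
15 | lithium 3-(ethoxycarbonyl)-5-methoxy-6-(QO)cyclohexa-1,5-dien-1-olate | CCOC(=O)C1CC(OC)=C(O[C@@H](C)[C@H](O[Si](C)(C)C(C)(C)C)c2cc(OC)c(O[Si](C(C)C)(C(C)C)C(C)C)c(OC)c2)C(O[Li])=C1 | intermediate (not isolated)
16 | ethyl 5-methoxy-3-oxo-4-(QO)cyclohexa-1,4-diene-1-carboxylate | CCOC(=O)C1=CC(=O)C(O[C@@H](C)[C@H](O[Si](C)(C)C(C)(C)C)c2cc(OC)c(O[Si](C(C)C)(C(C)C)C(C)C)c(OC)c2)=C(OC)C1 | intermediate (not isolated)
17 | ethyl 3-hydroxy-5-methoxy-4-(QO)benzoate | CCOC(=O)c1cc(O)c(O[C@@H](C)[C@H](O[Si](C)(C)C(C)(C)C)c2cc(OC)c(O[Si](C(C)C)(C(C)C)C(C)C)c(OC)c2)c(OC)c1 | intermediate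
18 | ethyl 3,5-dimethoxy-4-(QO)benzoate | CCOC(=O)c1cc(OC)c(O[C@@H](C)[C@H](O[Si](C)(C)C(C)(C)C)c2cc(OC)c(O[Si](C(C)C)(C(C)C)C(C)C)c(OC)c2)c(OC)c1 | intermediate
19 | [3,5-dimethoxy-4-(QO)phenyl]methanol | OCc1cc(OC)c(O[C@@H](C)[C@H](O[Si](C)(C)C(C)(C)C)c2cc(OC)c(O[Si](C(C)C)(C(C)C)C(C)C)c(OC)c2)c(OC)c1 | intermediate
20 | 3,5-dimethoxy-4-(QO)benzaldehyde | O=Cc1cc(OC)c(O[C@@H](C)[C@H](O[Si](C)(C)C(C)(C)C)c2cc(OC)c(O[Si](C(C)C)(C(C)C)C(C)C)c(OC)c2)c(OC)c1 | intermediate
21 | 5-(ethylsulfonyl)-1-phenyl-1H-tetrazole | CCS(=O)(=O)c1nnnn1-c1ccccc1 | starting material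
22 | potassium 1-[(1-phenyl-1H-tetrazol-5-yl)sulfonyl]ethan-1-ide | C[CH-]S(=O)(=O)c1nnnn1-c1ccccc1.[K+] | intermediate (not isolated)
23 | 1,3-dimethoxy-5-[(E)-prop-1-en-1-yl]-2-(QO)benzene (7-O-TBS, 4-O-TIPS ether of the target) | C/C=C/c1cc(OC)c(O[C@@H](C)[C@H](O[Si](C)(C)C(C)(C)C)c2cc(OC)c(O[Si](C(C)C)(C(C)C)C(C)C)c(OC)c2)c(OC)c1 | intermediate
24 | (1R,2S)-2-{2,6-dimethoxy-4-[(E)-prop-1-en-1-yl]phenoxy}-1-(4-hydroxy-3,5-dimethoxyphenyl)propan-1-ol | C/C=C/c1cc(OC)c(O[C@@H](C)[C@H](O)c2cc(OC)c(O)c(OC)c2)c(OC)c1 | target

## Step count and least certain steps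

Total: 16 steps. Longest linear sequence: 14 steps (steps 1, 2, 4–7 and 9–16, from 1 to 24).

**Step 9 (key step).** The carbenoid may be lost to Wolff rearrangement, dimerisation, attack on ring A or a second insertion into the acidic enol O–H of the product. The wanted path is slowed because the C8 hydroxyl sits beside a carbon that carries a bulky silyloxy group and an aryl ring.

The fallback forms the C8–O4' bond by displacement at C8 with inversion, using known reactions only. It sets out from the aryllithium 6 (made from 5 as in step 4), the purchased phenol A1 and purchased methyl (R)-lactate (C[C@@H](O)C(=O)OC), and it comes back to the route at 24.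
- Mitsunobu etherification (PPh3, diisopropyl azodicarboxylate, THF) should give methyl (S)-2-{2,6-dimethoxy-4-[(E)-prop-1-en-1-yl]phenoxy}propanoate F1.
- MeNH(OMe)·HCl and iPrMgCl should give (S)-2-{2,6-dimethoxy-4-[(E)-prop-1-en-1-yl]phenoxy}-N-methoxy-N-methylpropanamide F2.
- Addition of 6 at −78 °C should give (S)-2-{2,6-dimethoxy-4-[(E)-prop-1-en-1-yl]phenoxy}-1-[3,5-dimethoxy-4-(triisopropylsilyloxy)phenyl]propan-1-one F3.
- Zn(BH4)2 should reduce it under chelation to (1R,2S)-2-{2,6-dimethoxy-4-[(E)-prop-1-en-1-yl]phenoxy}-1-[3,5-dimethoxy-4-(triisopropylsilyloxy)phenyl]propan-1-ol F4 (the same compound as A9).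
- Bu4NF then gives 24.

**Step 11.** Enolisation may be incomplete or unselective. Possible causes are condensation of the enolate with the ethyl ester, proton exchange between unreacted enolate and the acidic dienone or phenol product, and sulfenylation without the following elimination.

The fallback aromatises before any methylation and uses no strong base. It sets out from 13 and comes back at 18.
- Soft enolisation with Me3SiOTf and Et3N should give ethyl 4-(QO)-3,5-bis(trimethylsilyloxy)cyclohexa-2,4-diene-1-carboxylate F5.
- Saegusa–Ito oxidation with Pd(OAc)2 in MeCN and a brief methanolysis should give ethyl 3,5-dihydroxy-4-(QO)benzoate F6.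
- MeI and K2CO3 in acetone methylate both phenols to 18.

**Step 5.** Facial selectivity may be poor if part of the reduction runs through an open, unchelated transition state of the bulky aryl ketone. The syn isomer would be hard to remove.

The fallback sets C7 by addition of the aryl group to an aldehyde instead of hydride to a ketone. It sets out from 2 and 6 and comes back at 8.
- iBu2AlH at −78 °C should reduce 2 to (S)-2-(benzyloxy)propanal F7.
- 6 is transmetalated with ClTi(OiPr)3 to [3,5-dimethoxy-4-(triisopropylsilyloxy)phenyl]triisopropoxytitanium F8.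
- The non-chelating titanium reagent should add under Felkin–Anh control to give the anti alcohol 8.

**Step 15.** The E/Z selectivity may be eroded, and the metalated sulfone may condense with itself before it meets the aldehyde.

The fallback replaces the sulfone by a chromium carbenoid. It sets out from 20 and comes back at 23 with no new intermediate. Takai–Utimoto ethylidenation with CH3CHI2 and CrCl2 (divalent chromium) in THF should give the E propenyl compound 23 directly.

## Further compounds

F1 | step 9 | methyl (S)-2-{2,6-dimethoxy-4-[(E)-prop-1-en-1-yl]phenoxy}propanoate | C/C=C/c1cc(OC)c(O[C@@H](C)C(=O)OC)c(OC)c1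
F2 | step 9 | (S)-2-{2,6-dimethoxy-4-[(E)-prop-1-en-1-yl]phenoxy}-N-methoxy-N-methylpropanamide | C/C=C/c1cc(OC)c(O[C@@H](C)C(=O)N(C)OC)c(OC)c1
F3 | step 9 | (S)-2-{2,6-dimethoxy-4-[(E)-prop-1-en-1-yl]phenoxy}-1-[3,5-dimethoxy-4-(triisopropylsilyloxy)phenyl]propan-1-one | C/C=C/c1cc(OC)c(O[C@@H](C)C(=O)c2cc(OC)c(O[Si](C(C)C)(C(C)C)C(C)C)c(OC)c2)c(OC)c1
F4 | step 9 | (1R,2S)-2-{2,6-dimethoxy-4-[(E)-prop-1-en-1-yl]phenoxy}-1-[3,5-dimethoxy-4-(triisopropylsilyloxy)phenyl]propan-1-ol | C/C=C/c1cc(OC)c(O[C@@H](C)[C@H](O)c2cc(OC)c(O[Si](C(C)C)(C(C)C)C(C)C)c(OC)c2)c(OC)c1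
F5 | step 11 | ethyl 4-(QO)-3,5-bis(trimethylsilyloxy)cyclohexa-2,4-diene-1-carboxylate | CCOC(=O)C1C=C(O[Si](C)(C)C)C(O[C@@H](C)[C@H](O[Si](C)(C)C(C)(C)C)c2cc(OC)c(O[Si](C(C)C)(C(C)C)C(C)C)c(OC)c2)=C(O[Si](C)(C)C)C1
F6 | step 11 | ethyl 3,5-dihydroxy-4-(QO)benzoate | CCOC(=O)c1cc(O)c(O[C@@H](C)[C@H](O[Si](C)(C)C(C)(C)C)c2cc(OC)c(O[Si](C(C)C)(C(C)C)C(C)C)c(OC)c2)c(O)c1
F7 | step 5 | (S)-2-(benzyloxy)propanal | C[C@H](OCc1ccccc1)C=O
F8 | step 5 | [3,5-dimethoxy-4-(triisopropylsilyloxy)phenyl]triisopropoxytitanium | CC(C)O[Ti](OC(C)C)(OC(C)C)c1cc(OC)c(O[Si](C(C)C)(C(C)C)C(C)C)c(OC)c1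
F0 | step 15 | none | none
A1 | alternative 1 | (E)-2,6-dimethoxy-4-(prop-1-en-1-yl)phenol | C/C=C/c1cc(OC)c(O)c(OC)c1
A2 | alternative 1 | 1-[4-(allyloxy)-3,5-dimethoxyphenyl]-2-{2,6-dimethoxy-4-[(E)-prop-1-en-1-yl]phenoxy}ethan-1-one | C/C=C/c1cc(OC)c(OCC(=O)c2cc(OC)c(OCC=C)c(OC)c2)c(OC)c1
A3 | alternative 1 | (S)-1-[4-(allyloxy)-3,5-dimethoxyphenyl]-2-{2,6-dimethoxy-4-[(E)-prop-1-en-1-yl]phenoxy}propan-1-one | C/C=C/c1cc(OC)c(O[C@@H](C)C(=O)c2cc(OC)c(OCC=C)c(OC)c2)c(OC)c1
A4 | alternative 1 | (1R,2S)-1-[4-(allyloxy)-3,5-dimethoxyphenyl]-2-{2,6-dimethoxy-4-[(E)-prop-1-en-1-yl]phenoxy}propan-1-ol | C/C=C/c1cc(OC)c(O[C@@H](C)[C@H](O)c2cc(OC)c(OCC=C)c(OC)c2)c(OC)c1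
A5 | alternative 2 | (S)-4-benzyl-3-({2,6-dimethoxy-4-[(E)-prop-1-en-1-yl]phenoxy}acetyl)-1,3-oxazolidine-2-thione | C/C=C/c1cc(OC)c(OCC(=O)N2C(=S)OC[C@@H]2Cc2ccccc2)c(OC)c1
A6 | alternative 2 | 3,5-dimethoxy-4-(triisopropylsilyloxy)benzaldehyde | O=Cc1cc(OC)c(O[Si](C(C)C)(C(C)C)C(C)C)c(OC)c1
A7 | alternative 2 | (S)-4-benzyl-3-[(2R,3R)-2-{2,6-dimethoxy-4-[(E)-prop-1-en-1-yl]phenoxy}-3-[3,5-dimethoxy-4-(triisopropylsilyloxy)phenyl]-3-hydroxypropanoyl]-1,3-oxazolidine-2-thione | C/C=C/c1cc(OC)c(O[C@@H](C(=O)N2C(=S)OC[C@@H]2Cc2ccccc2)[C@H](O)c2cc(OC)c(O[Si](C(C)C)(C(C)C)C(C)C)c(OC)c2)c(OC)c1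
A8 | alternative 3 | (S)-2-{2,6-dimethoxy-4-[(E)-prop-1-en-1-yl]phenoxy}propanal | C/C=C/c1cc(OC)c(O[C@@H](C)C=O)c(OC)c1
A9 | alternative 3 | (1R,2S)-2-{2,6-dimethoxy-4-[(E)-prop-1-en-1-yl]phenoxy}-1-[3,5-dimethoxy-4-(triisopropylsilyloxy)phenyl]propan-1-ol | C/C=C/c1cc(OC)c(O[C@@H](C)[C@H](O)c2cc(OC)c(O[Si](C(C)C)(C(C)C)C(C)C)c(OC)c2)c(OC)c1
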